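**Plan**
- Retrosynthesis: the benzyl ether on the outer phenol is cut last and the ArCH2 group is traced back to a diaryl ketone. The central ring is then opened at C1–C6 and C2–C3 (C1 carries the phenethyl chain, C2 the benzylic carbon), giving an aroyl alkyne and a 1,1-dimethoxy-3-silyloxybutadiene.
- Enabling feature: the central benzene ring is a resorcinol monoether with OMe on C3 (ortho to C2) and OH on C5 (para to C2). A ketene-acetal carbon and a silyl-enol-ether carbon of such a diene land in exactly these positions around an acyl-substituted alkyne.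
- The ynone is cut at the C(sp)–C(=O) bond (aroyl chloride plus terminal alkyne) and at the ArCH2–CH2 bond (benzyl bromide plus lithiated silylpropyne). The diene comes from 1,1-dimethoxyethene and acetyl chloride.
- Forward: both outer rings are bought. The ynone chain is joined in steps 1–3, the diene is made in steps 4–5, the central ring (the only ring formed) arises in step 6, then C=O is reduced to CH2 and the benzyl group is removed.
- Stereochemistry: the target has no stereogenic element. The only selectivity to be set is the regiochemistry of the cycloaddition, which also tells the two resorcinol oxygens apart.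

Key step: step 6

Remark: the target SMILES contains no stereocentre and no stereogenic double bond, so the compound is achiral and "single enantiomer" means the compound as drawn.

**Step 1**
Reactants: 1 1-(trimethylsilyl)propyne; 2 3-methoxybenzyl bromide
Product: 4 trimethyl[4-(3-methoxyphenyl)but-1-yn-1-yl]silane, via 3-lithio-1-(trimethylsilyl)propyne 3 (not isolated)
Conditions: n-BuLi, THF, −78 °C; then 2, −78 °C → rt
Reagents that add atoms: none
Why: Propargylic lithiation of the silyl-capped propyne followed by SN2 alkylation of the benzylic bromide at the CH2 terminus should give the homopropargyl arene, the silyl group blocking the alkyne terminus and disfavouring the allenyl isomer.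

**Step 2**
Reactants: 4 trimethyl[4-(3-methoxyphenyl)but-1-yn-1-yl]silane
Product: 5 1-(but-3-yn-1-yl)-3-methoxybenzene
Conditions: K2CO3 (cat.), MeOH, rt
Reagents that add atoms: none
Why: Base-catalysed methanolytic protodesilylation of an alkynylsilane cleaves only the C(sp)–Si bond and leaves the aryl methyl ether untouched.

**Step 3**
Reactants: 5 1-(but-3-yn-1-yl)-3-methoxybenzene; 6 4-(benzyloxy)benzoyl chloride
Product: 7 1-[4-(benzyloxy)phenyl]-5-(3-methoxyphenyl)pent-2-yn-1-one
Conditions: PdCl2(PPh3)2 (2 mol %), CuI (4 mol %), Et3N, THF, rt
Reagents that add atoms: none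
Why: Acyl Sonogashira coupling of an aroyl chloride with a terminal alkyne forms the C(sp)–C(=O) bond at room temperature, where the aroylpalladium species is intercepted by the copper acetylide before it can decarbonylate and the benzyl ether is inert.

**Step 4**
Reactants: 8 1,1-dimethoxyethene; 9 acetyl chloride
Product: 10 4,4-dimethoxybut-3-en-2-one
Conditions: Et3N, Et2O, 0 °C → rt
Reagents that add atoms: none
Why: C-Acylation of a ketene acetal: the nucleophilic CH2 carbon adds to the acid chloride and the resulting dimethoxycarbenium ion loses a proton to the amine, which should give the push–pull acylketene acetal.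

**Step 5**
Reactants: 10 4,4-dimethoxybut-3-en-2-one
Product: 11 1,1-dimethoxy-3-(trimethylsilyloxy)buta-1,3-diene
Conditions: TMSCl, Et3N, ZnCl2 (cat.), toluene, 40 °C
Reagents that add atoms: chlorotrimethylsilane, C[Si](C)(C)Cl
Why: Silyl enol ether formation under Danishefsky-type soft-enolisation conditions can only occur at the methyl group, the sole enolisable position, so a single 2-silyloxydiene is expected.

**Step 6**
Reactants: 7 1-[4-(benzyloxy)phenyl]-5-(3-methoxyphenyl)pent-2-yn-1-one; 11 1,1-dimethoxy-3-(trimethylsilyloxy)buta-1,3-diene
Product: 14 [4-(benzyloxy)phenyl]{4-hydroxy-2-methoxy-6-[2-(3-methoxyphenyl)ethyl]phenyl}methanone, via cyclohexa-1,4-diene cycloadduct 12 (not isolated), via aryl trimethylsilyl ether 13 (not isolated)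
Conditions: 11 (2.5 equiv), toluene, 100 °C (sealed tube); then 1 M HCl, THF, rt
Reagents that add atoms: none
Why: The electron-rich diene adds across the electron-poor triple bond of the ynone in a normal-electron-demand Diels–Alder reaction, either concerted and strongly asynchronous or as a Mukaiyama–Michael addition followed by closure onto the dimethoxycarbenium ion, forming the C1–C6 and C2–C3 bonds of the central ring. The closest known reaction type is the benzannulation of 1,1-dialkoxy-3-silyloxybuta-1,3-dienes with acetylenic ketones and esters, which gives resorcinol monoethers. The six-membered ring closes in [4+2] mode to the cyclohexa-1,4-diene 12, which aromatises by 1,4-elimination of methanol from the ketal carbon, and the aryl silyl ether 13 is hydrolysed to the phenol by the dilute acid. No stereocentre is created. The step needs regioselectivity, and this is secured by matched polarisation: the diene's CH2 terminus (largest HOMO coefficient) bonds to the ynone β-carbon that carries the phenethyl chain, so the ketal carbon ends up next to the aroyl-bearing carbon, placing OMe ortho and OH para to the aroyl group. Under thermal, Lewis-acid-free conditions the C≡C bond, not the C=O group, should act as the dienophile.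

**Step 7**
Reactants: 14 [4-(benzyloxy)phenyl]{4-hydroxy-2-methoxy-6-[2-(3-methoxyphenyl)ethyl]phenyl}methanone
Product: 16 4-[4-(benzyloxy)benzyl]-3-methoxy-5-[2-(3-methoxyphenyl)ethyl]phenol, via benzhydrol 15 (not isolated)
Conditions: Et3SiH (5 equiv), TFA, CH2Cl2, 0 °C → rt
Reagents that add atoms: none
Why: Ionic hydrogenation: the protonated electron-rich diaryl ketone accepts hydride from the silane to give benzhydrol 15, which ionises to a diarylmethyl cation (a protonated p-quinone methide stabilised by the para-OH, ortho-OMe and para-benzyloxy groups) that takes a second hydride from the excess silane, while the benzyl and methyl aryl ethers are stable to TFA at this temperature.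

**Step 8**
Reactants: 16 4-[4-(benzyloxy)benzyl]-3-methoxy-5-[2-(3-methoxyphenyl)ethyl]phenol
Product: 17 4-(4-hydroxybenzyl)-3-methoxy-5-[2-(3-methoxyphenyl)ethyl]phenol
Conditions: H2 (1 atm), 10% Pd/C, EtOAc/MeOH, rt
Reagents that add atoms: none
Why: Catalytic hydrogenolysis of the benzyl aryl ether over Pd/C frees the second phenol, and the diarylmethane C–C bonds, the aryl methyl ethers and the arene rings are not touched under these mild conditions.

**Compound list**
1 | 1-(trimethylsilyl)propyne | CC#C[Si](C)(C)C | starting material
2 | 3-methoxybenzyl bromide | COc1cccc(CBr)c1 | starting material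
3 | 3-lithio-1-(trimethylsilyl)propyne | [Li]CC#C[Si](C)(C)C | intermediate
4 | trimethyl[4-(3-methoxyphenyl)but-1-yn-1-yl]silane | COc1cccc(CCC#C[Si](C)(C)C)c1 | intermediate
5 | 1-(but-3-yn-1-yl)-3-methoxybenzene | COc1cccc(CCC#C)c1 | intermediate
6 | 4-(benzyloxy)benzoyl chloride | O=C(Cl)c1ccc(OCc2ccccc2)cc1 | starting material
7 | 1-[4-(benzyloxy)phenyl]-5-(3-methoxyphenyl)pent-2-yn-1-one | COc1cccc(CCC#CC(=O)c2ccc(OCc3ccccc3)cc2)c1 | intermediate
8 | 1,1-dimethoxyethene | C=C(OC)OC | starting material
9 | acetyl chloride | CC(=O)Cl | starting material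
10 | 4,4-dimethoxybut-3-en-2-one | CC(=O)C=C(OC)OC | intermediate
11 | 1,1-dimethoxy-3-(trimethylsilyloxy)buta-1,3-diene | C=C(O[Si](C)(C)C)C=C(OC)OC | intermediate
12 | [4-(benzyloxy)phenyl]{6,6-dimethoxy-2-[2-(3-methoxyphenyl)ethyl]-4-(trimethylsilyloxy)cyclohexa-1,4-dien-1-yl}methanone | COc1cccc(CCC2=C(C(=O)c3ccc(OCc4ccccc4)cc3)C(OC)(OC)C=C(O[Si](C)(C)C)C2)c1 | intermediate
13 | [4-(benzyloxy)phenyl]{2-methoxy-6-[2-(3-methoxyphenyl)ethyl]-4-(trimethylsilyloxy)phenyl}methanone | COc1cccc(CCc2cc(O[Si](C)(C)C)cc(OC)c2C(=O)c2ccc(OCc3ccccc3)cc2)c1 | intermediate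
14 | [4-(benzyloxy)phenyl]{4-hydroxy-2-methoxy-6-[2-(3-methoxyphenyl)ethyl]phenyl}methanone | COc1cccc(CCc2cc(O)cc(OC)c2C(=O)c2ccc(OCc3ccccc3)cc2)c1 | intermediate
15 | 4-{[4-(benzyloxy)phenyl](hydroxy)methyl}-3-methoxy-5-[2-(3-methoxyphenyl)ethyl]phenol (racemic) | COc1cccc(CCc2cc(O)cc(OC)c2C(O)c2ccc(OCc3ccccc3)cc2)c1 | intermediate
16 | 4-[4-(benzyloxy)benzyl]-3-methoxy-5-[2-(3-methoxyphenyl)ethyl]phenol | COc1cccc(CCc2cc(O)cc(OC)c2Cc2ccc(OCc3ccccc3)cc2)c1 | intermediate
17 | 4-(4-hydroxybenzyl)-3-methoxy-5-[2-(3-methoxyphenyl)ethyl]phenol | COc1cccc(CCc2cc(O)cc(OC)c2Cc2ccc(O)cc2)c1 | target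

**Step count**
Total: 8 steps. Longest linear sequence: 6 steps (steps 1, 2, 3, 6, 7, 8); steps 4 and 5 form the convergent diene branch.

**Steps most likely to fail**

Step 6. The cycloaddition may be too slow at the β-alkyl-substituted, aryl-conjugated ynone, so that the moisture-sensitive diene is lost by hydrolysis or oligomerisation before the ring closes, or the reaction may stop at an open-chain Michael adduct. The fallback sets out from alkyne 5 (with diene 11) and comes back to the route at benzhydrol 15. It replaces the aroyl group by a smaller, more electrophilic formyl group and attaches the outer 4-(benzyloxy)phenyl ring afterwards. Alkyne 5 would be lithiated (n-BuLi, THF, −78 °C) and formylated with DMF (inverse quench into aqueous KH2PO4) to give 5-(3-methoxyphenyl)pent-2-ynal F1. Cycloaddition with 11 (toluene, 60–80 °C; then 1 M HCl, THF) should pass through 6,6-dimethoxy-2-[2-(3-methoxyphenyl)ethyl]-4-(trimethylsilyloxy)cyclohexa-1,4-diene-1-carbaldehyde F2 and 2-methoxy-6-[2-(3-methoxyphenyl)ethyl]-4-(trimethylsilyloxy)benzaldehyde F3 to 4-hydroxy-2-methoxy-6-[2-(3-methoxyphenyl)ethyl]benzaldehyde F4. Addition of commercial 4-(benzyloxy)phenylmagnesium bromide (3 equiv, THF, 0 °C → rt, one equivalent being consumed by the phenol) should then give benzhydrol 15, which is reduced with Et3SiH/TFA as in step 7 to 16.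

Step 7. The diarylmethyl cation may be captured by the tethered 3-methoxyphenyl ring (seven-membered Friedel–Crafts closure, para to its OMe) faster than the silane delivers hydride, and prolonged exposure to TFA may start to cleave the benzyl ether. The fallback sets out from ketone 14 and comes back at target 17, avoiding a free cation in solution. LiAlH4 (THF, 0 °C → rt) would reduce 14 to benzhydrol 15, isolated this time. Hydrogenation over Pd/C (H2, 3–4 bar, EtOH, rt to 40 °C) should then hydrogenolyse the benzhydrylic C–OH bond on the metal surface and the benzyl ether in the same operation, giving 17 without passing through 16.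

Step 4. Acetyl chloride and triethylamine may generate ketene, which diverts the ketene acetal into [2+2] adducts, and the acid-sensitive ketene acetal may oligomerise before C-acylation is complete. The fallback sets out from acetyl chloride 9 and comes back at enone 10. Friedel–Crafts-type addition of 9 to commercial 1,1-dichloroethene (AlCl3, CH2Cl2, 0 °C) should give 4,4,4-trichlorobutan-2-one F5, which loses hydrogen chloride on distillation to give 4,4-dichlorobut-3-en-2-one F6. Double addition–elimination with NaOMe (2 equiv, MeOH, 0 °C) would replace both vinylic chlorides and give 10.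

**Further compounds**
F1 | step 6 | 5-(3-methoxyphenyl)pent-2-ynal | COc1cccc(CCC#CC=O)c1
F2 | step 6 | 6,6-dimethoxy-2-[2-(3-methoxyphenyl)ethyl]-4-(trimethylsilyloxy)cyclohexa-1,4-diene-1-carbaldehyde | COc1cccc(CCC2=C(C=O)C(OC)(OC)C=C(O[Si](C)(C)C)C2)c1
F3 | step 6 | 2-methoxy-6-[2-(3-methoxyphenyl)ethyl]-4-(trimethylsilyloxy)benzaldehyde | COc1cccc(CCc2cc(O[Si](C)(C)C)cc(OC)c2C=O)c1
F4 | step 6 | 4-hydroxy-2-methoxy-6-[2-(3-methoxyphenyl)ethyl]benzaldehyde | COc1cccc(CCc2cc(O)cc(OC)c2C=O)c1
F0 | step 7 | none | none
F5 | step 4 | 4,4,4-trichlorobutan-2-one | CC(=O)CC(Cl)(Cl)Cl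
F6 | step 4 | 4,4-dichlorobut-3-en-2-one | CC(=O)C=C(Cl)Cl
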